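Everything rests on opening ring C (O1–C2–C3–C4–C4a–C8a) of the all-cis (2R,3R,4R) flavan unit into a cationic 2-oxadiene, C4a=C8a–O1(+)=C2 (an aryloxycarbenium ion from 2,3-bis(benzyloxy)phenol and 4-(benzyloxy)benzaldehyde), and a cis-enediol two-carbon unit, C3=C4. A cationic [4+2] union (oxa-Povarov type) forms C2–C3 and C4–C4a in one operation and sets C2, C3 and C4. The 2π partner is a (Z)-2-acetoxyvinyl ether whose ether oxygen is O4 of the finished, benzyl-protected 2,3-trans-3,4-cis (2S,3R,4R) unit, so the C4–O–C4 ether exists before ring C does, and that unit is the source of facial control.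

Key step: step 13

Remark: 2,3-bis(benzyloxy)benzaldehyde is taken as a catalogue compound (otherwise one benzylation from 2,3-dihydroxybenzaldehyde).
Remark: (S)-t-BuPyOx, (S)-4-tert-butyl-2-(pyridin-2-yl)-4,5-dihydrooxazole, is assumed to deliver the aryl group to the chromone face that gives the (2R)-flavanone, by analogy with its sense on cyclic enones.

Step 1
Reactants: 1 2',3',4'-trihydroxyacetophenone (gallacetophenone)
Product: 2 1-[3,4-bis(benzyloxy)-2-hydroxyphenyl]ethan-1-one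
Conditions: BnBr (2.1 equiv), K2CO3, DMF, rt
Reagents that add atoms: benzyl bromide, BrCc1ccccc1
Why: Williamson etherification; the 2-OH is hydrogen-bonded to the ketone and least nucleophilic, so the 3- and 4-OH should be benzylated selectively.

Step 2
Reactants: 2 1-[3,4-bis(benzyloxy)-2-hydroxyphenyl]ethan-1-one
Product: 4 7,8-bis(benzyloxy)-4H-chromen-4-one, via enaminone 3 (not isolated)
Conditions: Me2NCH(OMe)2, toluene, 100 °C; then AcOH, 90 °C
Reagents that add atoms: N,N-dimethylformamide dimethyl acetal, COC(OC)N(C)C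
Why: Standard chromone synthesis: enaminone formation, then acid-mediated oxa-Michael addition of the phenol and loss of dimethylamine.

Step 3
Reactants: 4 7,8-bis(benzyloxy)-4H-chromen-4-one; 5 [4-(benzyloxy)phenyl]boronic acid
Product: 6 (2R)-7,8-bis(benzyloxy)-2-[4-(benzyloxy)phenyl]chroman-4-one
Conditions: Pd(OCOCF3)2 (5 mol %), (S)-t-BuPyOx (6 mol %), NH4PF6 (30 mol %), H2O (5 equiv), ClCH2CH2Cl, 60 °C
Reagents that add atoms: none
Why: Asymmetric conjugate addition of an arylboronic acid to a chromone with a cationic divalent-palladium pyridine-oxazoline catalyst, in which the ligand fixes the face of aryl transfer and so sets C2.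

Step 4
Reactants: 6 (2R)-7,8-bis(benzyloxy)-2-[4-(benzyloxy)phenyl]chroman-4-one
Product: 9 (2S,3S)-7,8-bis(benzyloxy)-2-[4-(benzyloxy)phenyl]-3-hydroxychroman-4-one, via silyl enol ether 7 (not isolated), via 3-silyloxy ketone 8 (not isolated)
Conditions: TMSOTf, Et3N, CH2Cl2, 0 °C; then dimethyldioxirane, acetone/CH2Cl2, −40 to 0 °C; then aq. citric acid, THF, rt
Reagents that add atoms: dimethyldioxirane, CC1(C)OO1
Why: Rubottom oxidation, in which soft enolisation avoids the free enolate that could open the pyranone ring and racemise C2, and the dioxirane attacks the enol ether face anti to the 2-aryl group to give the 2,3-trans ketol, which is also the more stable epimer.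

Step 5
Reactants: 9 (2S,3S)-7,8-bis(benzyloxy)-2-[4-(benzyloxy)phenyl]-3-hydroxychroman-4-one
Product: 10 (2S,3S)-3,7,8-tris(benzyloxy)-2-[4-(benzyloxy)phenyl]chroman-4-one
Conditions: BnBr, Ag2O, 4 Å MS, CH2Cl2, rt, dark
Reagents that add atoms: benzyl bromide, BrCc1ccccc1
Why: Silver-oxide-mediated O-benzylation, chosen because it is nearly neutral and should spare the base-sensitive α-ketol.

Step 6
Reactants: 10 (2S,3S)-3,7,8-tris(benzyloxy)-2-[4-(benzyloxy)phenyl]chroman-4-one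
Product: 11 (2S,3R,4R)-3,7,8-tris(benzyloxy)-2-[4-(benzyloxy)phenyl]chroman-4-ol
Conditions: LiBH(s-Bu)3, THF, −78 °C; then H2O
Reagents that add atoms: none
Why: Bulky trialkylborohydride reduction from the equatorial direction, anti to the vicinal equatorial benzyloxy group, should give the pseudo-axial 4-OH cis to O3, as 2-alkoxycyclohexanones give cis alcohols.

Step 7
Reactants: 11 (2S,3R,4R)-3,7,8-tris(benzyloxy)-2-[4-(benzyloxy)phenyl]chroman-4-ol
Product: 12 (2S,3R,4R)-4-(allyloxy)-3,7,8-tris(benzyloxy)-2-[4-(benzyloxy)phenyl]chromane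
Conditions: NaH, allyl bromide, n-Bu4NI (cat.), THF/DMF, 0 °C to rt
Reagents that add atoms: allyl bromide, C=CCBr
Why: Williamson etherification with retention at C4; the neighbouring benzyl ether cannot migrate.

Step 8
Reactants: 12 (2S,3R,4R)-4-(allyloxy)-3,7,8-tris(benzyloxy)-2-[4-(benzyloxy)phenyl]chromane
Product: 13 2-{[(2S,3R,4R)-3,7,8-tris(benzyloxy)-2-[4-(benzyloxy)phenyl]chroman-4-yl]oxy}acetaldehyde
Conditions: OsO4 (2 mol %), NaIO4 (4 equiv), 2,6-lutidine, 1,4-dioxane/H2O 3:1, rt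
Reagents that add atoms: osmium tetroxide, O=[Os](=O)(=O)=O (catalytic oxygen donor, turned over by sodium periodate, [Na+].[O-]I(=O)(=O)=O)
Why: Lemieux–Johnson cleavage of the terminal alkene, which should leave the electron-rich arenes and benzyl ethers untouched.

Step 9
Reactants: 13 2-{[(2S,3R,4R)-3,7,8-tris(benzyloxy)-2-[4-(benzyloxy)phenyl]chroman-4-yl]oxy}acetaldehyde
Product: 15 (Z)-2-{[(2S,3R,4R)-3,7,8-tris(benzyloxy)-2-[4-(benzyloxy)phenyl]chroman-4-yl]oxy}vinyl acetate, via potassium (Z)-enolate 14 (not isolated)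
Conditions: KN(SiMe3)2, THF, −78 °C (13 added to the base); then Ac2O, −78 °C
Reagents that add atoms: acetic anhydride, CC(=O)OC(C)=O
Why: Enolate O-acylation, in which potassium chelated between the enolate and α-ether oxygens should give the Z enolate and acetylation retains that geometry; the acetate makes O3 a poor donor so that O4 alone directs step 13.

Step 10
Reactants: 16 2,3-bis(benzyloxy)benzaldehyde
Product: 18 2,3-bis(benzyloxy)phenol, via aryl formate 17 (not isolated)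
Conditions: mCPBA, CH2Cl2, rt; then K2CO3, MeOH, rt
Reagents that add atoms: 3-chloroperoxybenzoic acid, OOC(=O)c1cccc(Cl)c1
Why: Dakin-type Baeyer–Villiger oxidation, in which the electron-rich ortho-alkoxy aryl group migrates and the formate is methanolysed.

Step 11
Reactants: 19 4-(benzyloxy)benzaldehyde
Product: 20 1-(benzyloxy)-4-(dimethoxymethyl)benzene
Conditions: HC(OMe)3, p-TsOH·H2O (cat.), MeOH, rt; then NaHCO3
Reagents that add atoms: trimethyl orthoformate, COC(OC)OC; methanol, CO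
Why: Acid-catalysed acetalisation driven by the orthoformate as water scavenger.

Step 12
Reactants: 20 1-(benzyloxy)-4-(dimethoxymethyl)benzene; 18 2,3-bis(benzyloxy)phenol
Product: 22 1,2-bis(benzyloxy)-3-{[4-(benzyloxy)phenyl](methoxy)methoxy}benzene (racemic), via α-chloro ether 21 (not isolated)
Conditions: AcCl, CH2Cl2, 0 °C to rt, evaporate; then 18, i-Pr2NEt, CH2Cl2, 0 °C
Reagents that add atoms: none
Why: Acetal–acyl chloride exchange gives the α-chloro ether, which O-alkylates the phenol as chloromethyl methyl ether does; the new acetal centre is lost in step 13.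

Step 13
Reactants: 22 1,2-bis(benzyloxy)-3-{[4-(benzyloxy)phenyl](methoxy)methoxy}benzene; 15 (Z)-2-{[(2S,3R,4R)-3,7,8-tris(benzyloxy)-2-[4-(benzyloxy)phenyl]chroman-4-yl]oxy}vinyl acetate
Product: 24 (2R,3R,4R)-7,8-bis(benzyloxy)-2-[4-(benzyloxy)phenyl]-4-{[(2S,3R,4R)-3,7,8-tris(benzyloxy)-2-[4-(benzyloxy)phenyl]chroman-4-yl]oxy}chroman-3-yl acetate, via aryloxycarbenium triflate 23 (not isolated)
Conditions: TMSOTf (1.2 equiv), 2,6-di-tert-butyl-4-methylpyridine (1.5 equiv), 4 Å MS, CH2Cl2, −78 °C; aq. NaHCO3 quench at −78 °C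
Reagents that add atoms: none
Why: Proposed new method: TMSOTf silylates the more basic methoxy oxygen of 22 and expels MeOSiMe3 to give the (E)-aryloxycarbenium ion 23, a cationic 2-oxadiene; the acetoxy-bearing carbon of 15 (β to the ether oxygen, the only strong donor, which fixes the regiochemistry) attacks the carbenium carbon to form C2–C3, and the O4-stabilised cation at C4 is captured by the only free ortho carbon of ring A, para to the 7-benzyloxy group, to form C4–C4a before the hindered base takes the proton. The closest known reaction type is the oxa-Povarov reaction (Lewis-acid-promoted formal [4+2] of aryl 2-oxadiene oxocarbenium ions from O-aryl O-methyl acetals with alkenes, giving 2,4-cis-chromans), together with the Povarov reaction of enol ethers; new are the 1-alkoxy-2-acyloxy alkene as 2π partner and the transfer of chirality from its alkoxy group. Ring C closes as an asynchronous [4+2] whose second bond is a 6-exo-trig Friedel–Crafts alkylation. C3 and C4 should inherit their cis relation from the (Z)-alkene by suprafacial addition, C2 should come out cis to both through the endo placement of the two oxygen substituents with respect to the (E)-oxocarbenium (the origin of 2,4-cis selectivity in Povarov chemistry), and the absolute sense should follow from attack on the alkene face turned away from the benzo ring of the (2S,3R,4R)-flavanyl group in the s-trans rotamer that keeps the vinyl carbon anti to its C3. The step needs ring closure to outrun both loss of the stabilised flavan-4-yl cation from the intermediate oxocarbenium and enol ether oligomerisation, which the intramolecular para-activated arene, −78 °C and the proton scavenger should secure; the π-facial selectivity is the least secure point.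

Step 14
Reactants: 24 (2R,3R,4R)-7,8-bis(benzyloxy)-2-[4-(benzyloxy)phenyl]-4-{[(2S,3R,4R)-3,7,8-tris(benzyloxy)-2-[4-(benzyloxy)phenyl]chroman-4-yl]oxy}chroman-3-yl acetate
Product: 25 (2R,3R,4R)-7,8-bis(benzyloxy)-2-[4-(benzyloxy)phenyl]-4-{[(2S,3R,4R)-3,7,8-tris(benzyloxy)-2-[4-(benzyloxy)phenyl]chroman-4-yl]oxy}chroman-3-ol
Conditions: K2CO3, MeOH/THF, rt
Reagents that add atoms: none
Why: Base-catalysed transesterification removes the acetate; no stereocentre is acidic and the benzyl ethers are inert.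

Step 15
Reactants: 25 (2R,3R,4R)-7,8-bis(benzyloxy)-2-[4-(benzyloxy)phenyl]-4-{[(2S,3R,4R)-3,7,8-tris(benzyloxy)-2-[4-(benzyloxy)phenyl]chroman-4-yl]oxy}chroman-3-ol
Product: 26 (2R,3R,4R)-2-(4-hydroxyphenyl)-4-{[(2S,3R,4R)-3,7,8-trihydroxy-2-(4-hydroxyphenyl)chroman-4-yl]oxy}chromane-3,7,8-triol
Conditions: H2 (1 atm), Pd(OH)2/C, THF/MeOH, rt, stopped at full debenzylation
Reagents that add atoms: none
Why: Hydrogenolysis of the seven O-benzyl groups, whose unhindered benzylic C–O bonds should cleave faster than the hindered ring-bound ones (C2–O1 and C4–O–C4), as in deprotection of benzylated proanthocyanidins; acid, which would ionise the C4–O–C4 ether, is avoided.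

Compound list
1 | 2',3',4'-trihydroxyacetophenone | CC(=O)c1ccc(O)c(O)c1O | starting material
2 | 1-[3,4-bis(benzyloxy)-2-hydroxyphenyl]ethan-1-one | CC(=O)c1ccc(OCc2ccccc2)c(OCc2ccccc2)c1O | intermediate
3 | (E)-1-[3,4-bis(benzyloxy)-2-hydroxyphenyl]-3-(dimethylamino)prop-2-en-1-one | CN(C)/C=C/C(=O)c1ccc(OCc2ccccc2)c(OCc2ccccc2)c1O | intermediate
4 | 7,8-bis(benzyloxy)-4H-chromen-4-one | O=c1ccoc2c1ccc(OCc1ccccc1)c2OCc1ccccc1 | intermediate
5 | [4-(benzyloxy)phenyl]boronic acid | OB(O)c1ccc(OCc2ccccc2)cc1 | starting material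
6 | (2R)-7,8-bis(benzyloxy)-2-[4-(benzyloxy)phenyl]chroman-4-one | O=C1c2ccc(OCc3ccccc3)c(OCc3ccccc3)c2O[C@@H](c2ccc(OCc3ccccc3)cc2)C1 | intermediate
7 | (2R)-7,8-bis(benzyloxy)-2-[4-(benzyloxy)phenyl]-4-(trimethylsilyloxy)-2H-chromene | C[Si](C)(C)OC1=C[C@H](c2ccc(OCc3ccccc3)cc2)Oc2c1ccc(OCc1ccccc1)c2OCc1ccccc1 | intermediate
8 | (2S,3S)-7,8-bis(benzyloxy)-2-[4-(benzyloxy)phenyl]-3-(trimethylsilyloxy)chroman-4-one | O=C1c2ccc(OCc3ccccc3)c(OCc3ccccc3)c2O[C@@H](c2ccc(OCc3ccccc3)cc2)[C@@H]1O[Si](C)(C)C | intermediate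
9 | (2S,3S)-7,8-bis(benzyloxy)-2-[4-(benzyloxy)phenyl]-3-hydroxychroman-4-one | O=C1c2ccc(OCc3ccccc3)c(OCc3ccccc3)c2O[C@@H](c2ccc(OCc3ccccc3)cc2)[C@@H]1O | intermediate
10 | (2S,3S)-3,7,8-tris(benzyloxy)-2-[4-(benzyloxy)phenyl]chroman-4-one | O=C1c2ccc(OCc3ccccc3)c(OCc3ccccc3)c2O[C@@H](c2ccc(OCc3ccccc3)cc2)[C@@H]1OCc1ccccc1 | intermediate
11 | (2S,3R,4R)-3,7,8-tris(benzyloxy)-2-[4-(benzyloxy)phenyl]chroman-4-ol | O[C@@H]1c2ccc(OCc3ccccc3)c(OCc3ccccc3)c2O[C@@H](c2ccc(OCc3ccccc3)cc2)[C@@H]1OCc1ccccc1 | intermediate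
12 | (2S,3R,4R)-4-(allyloxy)-3,7,8-tris(benzyloxy)-2-[4-(benzyloxy)phenyl]chromane | C=CCO[C@@H]1c2ccc(OCc3ccccc3)c(OCc3ccccc3)c2O[C@@H](c2ccc(OCc3ccccc3)cc2)[C@@H]1OCc1ccccc1 | intermediate
13 | 2-{[(2S,3R,4R)-3,7,8-tris(benzyloxy)-2-[4-(benzyloxy)phenyl]chroman-4-yl]oxy}acetaldehyde | O=CCO[C@@H]1c2ccc(OCc3ccccc3)c(OCc3ccccc3)c2O[C@@H](c2ccc(OCc3ccccc3)cc2)[C@@H]1OCc1ccccc1 | intermediate
14 | potassium (Z)-2-{[(2S,3R,4R)-3,7,8-tris(benzyloxy)-2-[4-(benzyloxy)phenyl]chroman-4-yl]oxy}ethen-1-olate | [K+].[O-]/C=C\O[C@@H]1c2ccc(OCc3ccccc3)c(OCc3ccccc3)c2O[C@@H](c2ccc(OCc3ccccc3)cc2)[C@@H]1OCc1ccccc1 | intermediate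
15 | (Z)-2-{[(2S,3R,4R)-3,7,8-tris(benzyloxy)-2-[4-(benzyloxy)phenyl]chroman-4-yl]oxy}vinyl acetate | CC(=O)O/C=C\O[C@@H]1c2ccc(OCc3ccccc3)c(OCc3ccccc3)c2O[C@@H](c2ccc(OCc3ccccc3)cc2)[C@@H]1OCc1ccccc1 | intermediate
16 | 2,3-bis(benzyloxy)benzaldehyde | O=Cc1cccc(OCc2ccccc2)c1OCc1ccccc1 | starting material
17 | 2,3-bis(benzyloxy)phenyl formate | O=COc1cccc(OCc2ccccc2)c1OCc1ccccc1 | intermediate
18 | 2,3-bis(benzyloxy)phenol | Oc1cccc(OCc2ccccc2)c1OCc1ccccc1 | intermediate
19 | 4-(benzyloxy)benzaldehyde | O=Cc1ccc(OCc2ccccc2)cc1 | starting material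
20 | 1-(benzyloxy)-4-(dimethoxymethyl)benzene | COC(OC)c1ccc(OCc2ccccc2)cc1 | intermediate
21 | 1-(benzyloxy)-4-[chloro(methoxy)methyl]benzene | COC(Cl)c1ccc(OCc2ccccc2)cc1 | intermediate
22 | 1,2-bis(benzyloxy)-3-{[4-(benzyloxy)phenyl](methoxy)methoxy}benzene (racemic) | COC(Oc1cccc(OCc2ccccc2)c1OCc1ccccc1)c1ccc(OCc2ccccc2)cc1 | intermediate
23 | (E)-[4-(benzyloxy)benzylidene][2,3-bis(benzyloxy)phenyl]oxonium trifluoromethanesulfonate | c1ccc(COc2ccc(/C=[O+]/c3cccc(OCc4ccccc4)c3OCc3ccccc3)cc2)cc1.[O-]S(=O)(=O)C(F)(F)F | intermediate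
24 | (2R,3R,4R)-7,8-bis(benzyloxy)-2-[4-(benzyloxy)phenyl]-4-{[(2S,3R,4R)-3,7,8-tris(benzyloxy)-2-[4-(benzyloxy)phenyl]chroman-4-yl]oxy}chroman-3-yl acetate | c1ccccc1COc1ccc([C@H]2Oc3c(ccc(OCc4ccccc4)c3OCc3ccccc3)[C@@H](O[C@@H]3c4ccc(OCc5ccccc5)c(OCc5ccccc5)c4O[C@@H](c4ccc(OCc5ccccc5)cc4)[C@@H]3OCc3ccccc3)[C@H]2OC(C)=O)cc1 | intermediate
25 | (2R,3R,4R)-7,8-bis(benzyloxy)-2-[4-(benzyloxy)phenyl]-4-{[(2S,3R,4R)-3,7,8-tris(benzyloxy)-2-[4-(benzyloxy)phenyl]chroman-4-yl]oxy}chroman-3-ol | c1ccccc1COc1ccc([C@H]2Oc3c(ccc(OCc4ccccc4)c3OCc3ccccc3)[C@@H](O[C@@H]3c4ccc(OCc5ccccc5)c(OCc5ccccc5)c4O[C@@H](c4ccc(OCc5ccccc5)cc4)[C@@H]3OCc3ccccc3)[C@H]2O)cc1 | intermediate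
26 | (2R,3R,4R)-2-(4-hydroxyphenyl)-4-{[(2S,3R,4R)-3,7,8-trihydroxy-2-(4-hydroxyphenyl)chroman-4-yl]oxy}chromane-3,7,8-triol | Oc1ccc([C@H]2Oc3c(ccc(O)c3O)[C@@H](O[C@@H]3c4ccc(O)c(O)c4O[C@@H](c4ccc(O)cc4)[C@@H]3O)[C@H]2O)cc1 | target

Total step count: 15. Longest linear sequence: 12 steps (steps 1–9, then 13–15).

Steps most likely to fail

1. Step 13 (proposed new method). What may go wrong: poor π-facial or endo selectivity in the union, or cleavage of the flavan-4-yl–oxygen bond in the cationic intermediate before ring closure. The fallback uses known reactions only, sets out from chromone 4 and alcohol 11, and rejoins the route at 25. Conjugate addition of 5 to 4 as in step 3, but with (R)-t-BuPyOx, should give the (2S)-flavanone F1. NaBH4 (MeOH/THF, 0 °C) should give the 2,4-cis-flavan-4-ol F2, and Burgess reagent (toluene, 50 °C) the (2S)-flav-3-ene F3. Dimethyldioxirane (acetone, −40 °C) should add anti to the 2-aryl group to give the epoxide F4. Alcohol 11 then opens F4 at the benzylic C4 with inversion (pyridinium p-toluenesulfonate cat., 4 Å MS, CH2Cl2, −20 °C) to give the 2,3-trans-3,4-trans ether alcohol F5, which already holds the C4–O–C4 ether and the required C2 and C4 centres. Dess–Martin periodinane (NaHCO3, CH2Cl2) gives the flavan-3-one F6, and LiBH(s-Bu)3 (THF, −78 °C), attacking anti to the two flanking substituents, should give the all-cis alcohol 25.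

2. Step 9. What may go wrong: incomplete Z selectivity in the enolisation and self-aldol condensation of the aldehyde enolate. The fallback sets out from aldehyde 13 and rejoins at 15. Soft enolisation (Me3SiCl, Et3N, MeCN, rt) should give the (Z)-trimethylsilyl enol ether F7 without a free enolate. MeLi (THF, 0 °C) then releases the lithium enolate with retention of geometry, and Ac2O (−78 °C) acetylates it to 15.

3. Step 6. What may go wrong: poor facial selectivity of hydride delivery, leaving the 3,4-trans alcohol as a major product. The fallback sets out from ketone 10 and rejoins at 11. NaBH4 (MeOH/THF, 0 °C, axial delivery) should give the 3,4-trans alcohol F8. Mitsunobu inversion (4-nitrobenzoic acid, PPh3, diisopropyl azodicarboxylate, THF, 0 °C) should give the 3,4-cis 4-nitrobenzoate F9, and K2CO3/MeOH releases 11.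

Further compounds
F1 | step 13 | (2S)-7,8-bis(benzyloxy)-2-[4-(benzyloxy)phenyl]chroman-4-one | O=C1c2ccc(OCc3ccccc3)c(OCc3ccccc3)c2O[C@H](c2ccc(OCc3ccccc3)cc2)C1
F2 | step 13 | (2S,4S)-7,8-bis(benzyloxy)-2-[4-(benzyloxy)phenyl]chroman-4-ol | O[C@@H]1c2ccc(OCc3ccccc3)c(OCc3ccccc3)c2O[C@H](c2ccc(OCc3ccccc3)cc2)C1
F3 | step 13 | (2S)-7,8-bis(benzyloxy)-2-[4-(benzyloxy)phenyl]-2H-chromene | C1=C[C@@H](c2ccc(OCc3ccccc3)cc2)Oc2c1ccc(OCc1ccccc1)c2OCc1ccccc1
F4 | step 13 | (2R,3S,4S)-7,8-bis(benzyloxy)-2-[4-(benzyloxy)phenyl]-3,4-epoxychromane (epoxide anti to the aryl group) | O1[C@H]2c3ccc(OCc4ccccc4)c(OCc4ccccc4)c3O[C@H](c3ccc(OCc4ccccc4)cc3)[C@@H]12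
F5 | step 13 | (2R,3S,4R)-7,8-bis(benzyloxy)-2-[4-(benzyloxy)phenyl]-4-{[(2S,3R,4R)-3,7,8-tris(benzyloxy)-2-[4-(benzyloxy)phenyl]chroman-4-yl]oxy}chroman-3-ol | c1ccccc1COc1ccc([C@H]2Oc3c(ccc(OCc4ccccc4)c3OCc3ccccc3)[C@@H](O[C@@H]3c4ccc(OCc5ccccc5)c(OCc5ccccc5)c4O[C@@H](c4ccc(OCc5ccccc5)cc4)[C@@H]3OCc3ccccc3)[C@@H]2O)cc1
F6 | step 13 | (2R,4R)-7,8-bis(benzyloxy)-2-[4-(benzyloxy)phenyl]-4-{[(2S,3R,4R)-3,7,8-tris(benzyloxy)-2-[4-(benzyloxy)phenyl]chroman-4-yl]oxy}chroman-3-one | c1ccccc1COc1ccc([C@H]2Oc3c(ccc(OCc4ccccc4)c3OCc3ccccc3)[C@@H](O[C@@H]3c4ccc(OCc5ccccc5)c(OCc5ccccc5)c4O[C@@H](c4ccc(OCc5ccccc5)cc4)[C@@H]3OCc3ccccc3)C2=O)cc1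
F7 | step 9 | (2S,3R,4R)-3,7,8-tris(benzyloxy)-2-[4-(benzyloxy)phenyl]-4-{[(Z)-2-(trimethylsilyloxy)vinyl]oxy}chromane | C[Si](C)(C)O/C=C\O[C@@H]1c2ccc(OCc3ccccc3)c(OCc3ccccc3)c2O[C@@H](c2ccc(OCc3ccccc3)cc2)[C@@H]1OCc1ccccc1
F8 | step 6 | (2S,3R,4S)-3,7,8-tris(benzyloxy)-2-[4-(benzyloxy)phenyl]chroman-4-ol | O[C@H]1c2ccc(OCc3ccccc3)c(OCc3ccccc3)c2O[C@@H](c2ccc(OCc3ccccc3)cc2)[C@@H]1OCc1ccccc1
F9 | step 6 | (2S,3S,4R)-3,7,8-tris(benzyloxy)-2-[4-(benzyloxy)phenyl]chroman-4-yl 4-nitrobenzoate | O=C(O[C@@H]1c2ccc(OCc3ccccc3)c(OCc3ccccc3)c2O[C@@H](c2ccc(OCc3ccccc3)cc2)[C@@H]1OCc1ccccc1)c1ccc([N+](=O)[O-])cc1
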